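The route disconnects the ring-fusion bond C3a–C8a of the hydroazulene. C3a sits between two oxygen-bearing carbons (C3, C4) and next to quaternary C8a, so the five- and seven-membered rings are read as the product of a pinacol-type 1,2-shift in a cis-fused decalin: in a 7,8,8a-triol 8-mesylate the angular carbon migrates from the carbinol carbon to the sulfonate carbon. This single step forms C3a–C8a, contracts ring B to the cyclopentane, expands ring A to the cycloheptanone, inverts C3a, keeps C8a and leaves the tertiary carbinol C3 in place. All stereocentres are relayed from (R)-carvone through the rigid decalin.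

Key step: step 9

Remark on locants: the target and compounds 14–19 carry octahydroazulene locants (C3 tertiary carbinol, C3a, C4 ester carbon, C6, C8a). The decalins 9–13 carry naphthalene locants (C2, C4a, C7, C8, C8a); ring A holds C1–C4, ring B holds C5–C8.
Assumption: 4-iodo-2-methylbut-1-ene (3) and 4-acetoxybenzoic acid (17) are bought as catalogue compounds.

Step 1
Reactants: 1 (R)-(−)-carvone
Product: 2 (5R)-2-methyl-5-(propan-2-yl)cyclohex-2-en-1-one
Conditions: H2 (1 atm), RhCl(PPh3)3 (cat.), benzene, rt
Reagents that add atoms: none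
Why: Homogeneous hydrogenation with RhCl(PPh3)3 should reduce only the unhindered 1,1-disubstituted isopropenyl olefin and leave the trisubstituted enone and the C5 stereocentre untouched.

Step 2
Reactants: 2 (5R)-2-methyl-5-(propan-2-yl)cyclohex-2-en-1-one; 3 4-iodo-2-methylbut-1-ene
Product: 5 (2R,5R)-2-methyl-2-(3-methylbut-3-en-1-yl)-5-(propan-2-yl)cyclohexan-1-one, via lithium enolate 4 (not isolated)
Conditions: Li, NH3(l), t-BuOH (1 equiv), THF, −78 °C; then 3, −78 → −33 °C
Reagents that add atoms: none
Why: Dissolving-metal reductive alkylation gives the regiodefined enolate 4, which should be alkylated by axial attack on the half-chair with isopropyl equatorial, so the chain enters cis to isopropyl (2R); the minor C2 epimer has to be removed here, because C5 is flattened in step 3 and that epimer would then become the enantiomer.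

Step 3
Reactants: 5 (2R,5R)-2-methyl-2-(3-methylbut-3-en-1-yl)-5-(propan-2-yl)cyclohexan-1-one
Product: 6 (6S)-6-methyl-6-(3-methylbut-3-en-1-yl)-3-(propan-2-yl)cyclohex-2-en-1-one
Conditions: 2-iodoxybenzoic acid (IBX), DMSO, 70 °C
Reagents that add atoms: none
Why: IBX dehydrogenation of a ketone through its enol; only C6 carries α-hydrogens (C2 is quaternary), so the conjugated 3-isopropyl enone should form, with loss of the C5 stereocentre after it has done its work.

Step 4
Reactants: 6 (6S)-6-methyl-6-(3-methylbut-3-en-1-yl)-3-(propan-2-yl)cyclohex-2-en-1-one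
Product: 8 (6R)-6-methyl-6-(3-oxobutyl)-3-(propan-2-yl)cyclohex-2-en-1-one, via secondary ozonide 7 (not isolated)
Conditions: O3, CH2Cl2, −78 °C (Sudan red 7B end point); then Me2S, −78 °C → rt
Reagents that add atoms: ozone, [O-][O+]=O
Why: Ozonolysis: ozone should react far faster with the electron-rich 1,1-disubstituted olefin than with the conjugated enone, and reductive work-up of ozonide 7 unveils the methyl ketone.

Step 5
Reactants: 8 (6R)-6-methyl-6-(3-oxobutyl)-3-(propan-2-yl)cyclohex-2-en-1-one
Product: 9 (4aR,8aS)-8a-hydroxy-4a-methyl-7-(propan-2-yl)-3,4,4a,5,6,8a-hexahydronaphthalen-2(1H)-one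
Conditions: LiN(i-Pr)2, THF, −78 → −45 °C; AcOH quench at −78 °C
Reagents that add atoms: none
Why: Kinetic intramolecular aldol addition: the CH3 enolate adds 1,2 to the ring carbonyl (six-membered ring; the enone β-carbon is out of reach), and attack anti to the pseudoaxial methyl should give the cis-fused ketol as in Robinson annulation ketols, with 8a-OH cis to 4a-CH3 (8aS).

Step 6
Reactants: 9 (4aR,8aS)-8a-hydroxy-4a-methyl-7-(propan-2-yl)-3,4,4a,5,6,8a-hexahydronaphthalen-2(1H)-one
Product: 11 (4aR,7R,8S,8aR)-7,8,8a-trihydroxy-4a-methyl-7-(propan-2-yl)octahydronaphthalen-2(1H)-one, via osmate ester TMEDA adduct 10 (not isolated)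
Conditions: OsO4 (1 equiv), TMEDA, CH2Cl2, −78 °C; then aq. NaHSO3, THF, rt
Reagents that add atoms: osmium tetroxide, O=[Os](=O)(=O)=O
Why: Hydroxyl-directed syn-dihydroxylation with OsO4·TMEDA: hydrogen bonding to the pseudoaxial 8a-OH and the convex face of the cis-decalin should both deliver osmium to the face of 8a-OH and 4a-CH3, setting C7 (R) and C8 (S).

Step 7
Reactants: 11 (4aR,7R,8S,8aR)-7,8,8a-trihydroxy-4a-methyl-7-(propan-2-yl)octahydronaphthalen-2(1H)-one
Product: 12 (4aS,7R,8S,8aR)-4a-methyl-2-methylidene-7-(propan-2-yl)decahydronaphthalene-7,8,8a-triol (locants as in 11)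
Conditions: Zn, CH2Br2, TiCl4, THF–CH2Cl2, 0 °C → rt
Reagents that add atoms: dibromomethane, BrCBr
Why: Takai–Lombardo methylenation is non-basic, so the retro-aldol-prone β-hydroxy ketone and the free hydroxyls should survive while the C2 carbonyl becomes the exocyclic methylene that later turns into the C6 methyl; no stereocentre changes.

Step 8
Reactants: 12 (4aS,7R,8S,8aR)-4a-methyl-2-methylidene-7-(propan-2-yl)decahydronaphthalene-7,8,8a-triol
Product: 13 (4aS,7R,8S,8aR)-7,8a-dihydroxy-4a-methyl-2-methylidene-7-(propan-2-yl)decahydronaphthalen-8-yl methanesulfonate (locants as in 11)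
Conditions: MsCl (1.2 equiv), Et3N, CH2Cl2, −30 °C
Reagents that add atoms: methanesulfonyl chloride, CS(Cl)(=O)=O
Why: Sulfonylation: only the secondary, equatorial 8-OH should be mesylated, the two tertiary hydroxyls being far slower, and the configuration at C8 is retained.

Step 9
Reactants: 13 (4aS,7R,8S,8aR)-7,8a-dihydroxy-4a-methyl-2-methylidene-7-(propan-2-yl)decahydronaphthalen-8-yl methanesulfonate
Product: 14 (3R,3aR,8aS)-3-hydroxy-8a-methyl-6-methylidene-3-(propan-2-yl)octahydroazulen-4(1H)-one
Conditions: Et3Al, CH2Cl2, −78 → 0 °C; aq. potassium sodium tartrate work-up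
Reagents that add atoms: none
Why: Tsuchihashi–Suzuki pinacol-type rearrangement: Et3Al turns the hydroxyls into aluminium alkoxides and activates the mesylate, the lone pair on O8a pushes, and the ring-fusion bond C8a–C4a, antiperiplanar to the equatorial C8–OMs bond in the chair with isopropyl equatorial, migrates to C8 as mesylate leaves. The closest known reaction type is the base- or organoaluminium-promoted rearrangement of cis-fused decalin vicinal diol monosulfonates (secondary sulfonate next to the angular carbinol) to hydroazulenones. The new bond C8–C4a (C3a–C8a of the product) closes both rings at once by a suprafacial 1,2-alkyl shift through a three-centre transition state: ring B contracts from six to five members while ring A expands from six to seven, and the old C4a–C8a bond, absent from the target, is given up. C3a is fixed by inversion at the sulfonate carbon (configured by the directed dihydroxylation), C8a by retention in the migrating carbon (set in step 2), and C3 is the untouched C7 carbinol, so all three should come out as in the target (the descriptor 3aR in the ketone is a priority effect only). The step needs migration of C4a and not of C6 (the other antiperiplanar ring bond, which the 7-alkoxide could push) or of C1: C1 is gauche to the leaving group, no β-hydrogen is available for elimination, the cis-hydroxyls cannot close an epoxide, and the fully substituted C4a should outrun the CH2 carbon C6 as migrating group. The product stays a chelated aluminium aldolate at low temperature, which should suppress retro-aldol cleavage.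

Step 10
Reactants: 14 (3R,3aR,8aS)-3-hydroxy-8a-methyl-6-methylidene-3-(propan-2-yl)octahydroazulen-4(1H)-one
Product: 15 (3R,3aR,8aS)-3-hydroxy-6,8a-dimethyl-3-(propan-2-yl)-2,3,3a,7,8,8a-hexahydroazulen-4(1H)-one
Conditions: DBU (0.2 equiv), CH2Cl2, rt
Reagents that add atoms: none
Why: Base-catalysed isomerisation of the β,γ-unsaturated exo-methylene ketone to the conjugated trisubstituted enone through the dienolate; C3a should stay as set, since the trans ring fusion with the carbonyl anti to isopropyl is expected to be the more stable epimer.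

Step 11
Reactants: 15 (3R,3aR,8aS)-3-hydroxy-6,8a-dimethyl-3-(propan-2-yl)-2,3,3a,7,8,8a-hexahydroazulen-4(1H)-one
Product: 16 (3R,3aS,4S,8aS)-6,8a-dimethyl-3-(propan-2-yl)-1,2,3,3a,4,7,8,8a-octahydroazulene-3,4-diol
Conditions: Me4NBH(OAc)3, MeCN–AcOH, −30 °C
Reagents that add atoms: none
Why: Evans–Saksena reduction: the tertiary 3-OH binds the triacetoxyborohydride and should deliver hydride intramolecularly to the carbonyl face syn to it, giving the 1,3-anti diol, that is the 4S carbinol with its oxygen trans to 3-OH.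

Step 12
Reactants: 16 (3R,3aS,4S,8aS)-6,8a-dimethyl-3-(propan-2-yl)-1,2,3,3a,4,7,8,8a-octahydroazulene-3,4-diol; 17 4-acetoxybenzoic acid
Product: 18 (3R,3aS,4S,8aS)-3-hydroxy-6,8a-dimethyl-3-(propan-2-yl)-1,2,3,3a,4,7,8,8a-octahydroazulen-4-yl 4-(acetyloxy)benzoate
Conditions: DCC, DMAP (cat.), CH2Cl2, 0 °C → rt
Reagents that add atoms: none
Why: Steglich esterification: the secondary allylic 4-OH should be acylated while the tertiary 3-OH is not, and no stereocentre is touched.

Step 13
Reactants: 18 (3R,3aS,4S,8aS)-3-hydroxy-6,8a-dimethyl-3-(propan-2-yl)-1,2,3,3a,4,7,8,8a-octahydroazulen-4-yl 4-(acetyloxy)benzoate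
Product: 19 (3R,3aS,4S,8aS)-3-hydroxy-6,8a-dimethyl-3-(propan-2-yl)-1,2,3,3a,4,7,8,8a-octahydroazulen-4-yl 4-hydroxybenzoate
Conditions: pyrrolidine, CH2Cl2, 0 °C → rt
Reagents that add atoms: none
Why: Aminolysis of the aryl acetate, an activated ester, should be much faster than attack on the hindered alkyl benzoate and frees the phenol to give the target.

Compound list
1 | (R)-(−)-carvone, (5R)-2-methyl-5-(prop-1-en-2-yl)cyclohex-2-en-1-one | CC1=CC[C@H](CC1=O)C(C)=C | starting material
2 | (5R)-2-methyl-5-(propan-2-yl)cyclohex-2-en-1-one | CC1=CC[C@H](CC1=O)C(C)C | intermediate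
3 | 4-iodo-2-methylbut-1-ene | CC(=C)CCI | starting material
4 | lithium (5R)-2-methyl-5-(propan-2-yl)cyclohex-1-en-1-olate | CC1=C([O-])C[C@H](C(C)C)CC1.[Li+] | intermediate
5 | (2R,5R)-2-methyl-2-(3-methylbut-3-en-1-yl)-5-(propan-2-yl)cyclohexan-1-one (side chain cis to isopropyl) | O=C1C[C@H](C(C)C)CC[C@]1(C)CCC(C)=C | intermediate
6 | (6S)-6-methyl-6-(3-methylbut-3-en-1-yl)-3-(propan-2-yl)cyclohex-2-en-1-one | O=C1C=C(C(C)C)CC[C@]1(C)CCC(C)=C | intermediate
7 | 3-methyl-3-{2-[(1R)-1-methyl-2-oxo-4-(propan-2-yl)cyclohex-3-en-1-yl]ethyl}-1,2,4-trioxolane (secondary ozonide, both epimers at the trioxolane carbon) | CC1(CC[C@@]2(C)CCC(C(C)C)=CC2=O)OCOO1 | intermediate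
8 | (6R)-6-methyl-6-(3-oxobutyl)-3-(propan-2-yl)cyclohex-2-en-1-one | O=C1C=C(C(C)C)CC[C@]1(C)CCC(C)=O | intermediate
9 | (4aR,8aS)-8a-hydroxy-4a-methyl-7-(propan-2-yl)-3,4,4a,5,6,8a-hexahydronaphthalen-2(1H)-one (cis-fused, 8a-OH cis to 4a-CH3) | O=C1CC[C@@]2(C)CCC(C(C)C)=C[C@@]2(O)C1 | intermediate
10 | cyclic dioxo-osmium diolate (osmate ester) of 11 across O7 and O8, TMEDA adduct; O7, O8, 8a-OH and 4a-CH3 on one face | O=C1CC[C@@]2(C)CC[C@]3(C(C)C)O[Os](=O)(=O)O[C@@H]3[C@@]2(O)C1.CN(C)CCN(C)C | intermediate
11 | (4aR,7R,8S,8aR)-7,8,8a-trihydroxy-4a-methyl-7-(propan-2-yl)octahydronaphthalen-2(1H)-one (cis-fused, three hydroxyls and 4a-CH3 on one face) | O=C1CC[C@@]2(C)CC[C@@](O)(C(C)C)[C@H](O)[C@@]2(O)C1 | intermediate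
12 | (4aS,7R,8S,8aR)-4a-methyl-2-methylidene-7-(propan-2-yl)decahydronaphthalene-7,8,8a-triol (locants as in 11) | C=C1CC[C@@]2(C)CC[C@@](O)(C(C)C)[C@H](O)[C@@]2(O)C1 | intermediate
13 | (4aS,7R,8S,8aR)-7,8a-dihydroxy-4a-methyl-2-methylidene-7-(propan-2-yl)decahydronaphthalen-8-yl methanesulfonate (locants as in 11) | C=C1CC[C@@]2(C)CC[C@@](O)(C(C)C)[C@H](OS(C)(=O)=O)[C@@]2(O)C1 | intermediate
14 | (3R,3aR,8aS)-3-hydroxy-8a-methyl-6-methylidene-3-(propan-2-yl)octahydroazulen-4(1H)-one (trans-fused, 3-OH cis to 8a-CH3 and to C4) | C=C1CC[C@@]2(C)CC[C@@](O)(C(C)C)[C@@H]2C(=O)C1 | intermediate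
15 | (3R,3aR,8aS)-3-hydroxy-6,8a-dimethyl-3-(propan-2-yl)-2,3,3a,7,8,8a-hexahydroazulen-4(1H)-one | CC1=CC(=O)[C@@H]2[C@@](C)(CC1)CC[C@@]2(O)C(C)C | intermediate
16 | (3R,3aS,4S,8aS)-6,8a-dimethyl-3-(propan-2-yl)-1,2,3,3a,4,7,8,8a-octahydroazulene-3,4-diol | CC1=C[C@H](O)[C@@H]2[C@@](C)(CC1)CC[C@@]2(O)C(C)C | intermediate
17 | 4-acetoxybenzoic acid | CC(=O)Oc1ccc(cc1)C(O)=O | starting material
18 | (3R,3aS,4S,8aS)-3-hydroxy-6,8a-dimethyl-3-(propan-2-yl)-1,2,3,3a,4,7,8,8a-octahydroazulen-4-yl 4-(acetyloxy)benzoate | CC1=C[C@H](OC(=O)c2ccc(OC(C)=O)cc2)[C@@H]2[C@@](C)(CC1)CC[C@@]2(O)C(C)C | intermediate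
19 | (3R,3aS,4S,8aS)-3-hydroxy-6,8a-dimethyl-3-(propan-2-yl)-1,2,3,3a,4,7,8,8a-octahydroazulen-4-yl 4-hydroxybenzoate | CC1=C[C@H](OC(=O)c2ccc(O)cc2)[C@@H]2[C@@](C)(CC1)CC[C@@]2(O)C(C)C | target

Total step count: 13. Longest linear sequence: 13 steps (from 1; 3 and 17 are bought).

Steps most likely to fail

Step 9 (key step). The 1,2-shift may be driven from the wrong side: the 7-alkoxide can push the C7–C6 bond onto C8, which contracts ring B without expanding ring A. The aluminium aldolate may also fragment by retro-aldol on warming. The fallback sets out from ketol 9. Hydroxyl-directed epoxidation (VO(acac)2, t-BuOOH, CH2Cl2) should give the syn-epoxy ketol F1, and Takai–Lombardo methylenation the epoxy alcohol F2. Treatment of F2 with BF3·OEt2 (CH2Cl2, −78 °C) is a semipinacol rearrangement of a 2,3-epoxy alcohol; O7 is tied up in the oxirane that leaves from C8, so only O8a can push. This fallback carries its own risk of the oxirane opening at the tertiary C7. The route is rejoined at 14.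

Step 5. The aldol addition to the hindered, conjugated carbonyl may be slow or reverse, and the aldolate may dehydrate toward the linear dienone during quench and isolation. The fallback sets out from enone 6. A type-2 intramolecular carbonyl–ene cyclisation of the isopropenyl chain onto the ring carbonyl (Me2AlCl, CH2Cl2, −78 °C) should give the cis-fused dienol F3, which already carries the exocyclic methylene. Directed dihydroxylation of its allylic olefin with OsO4·TMEDA then rejoins the route at 12, bypassing steps 4 to 7.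

Step 2. C-alkylation of the tetrasubstituted enolate by an unactivated primary iodide may be sluggish, with proton exchange, elimination of HI from 3 and eroded facial selectivity. The fallback sets out from 2. Conjugate reduction with LiBH(s-Bu)3 and trapping with Me3SiCl should give the silyl enol ether F4. Mukaiyama–Michael addition to methyl vinyl ketone (TiCl4, CH2Cl2, −78 °C) gives the diketone F5, and Wittig methylenation (Ph3P=CH2, one equivalent) of its unhindered methyl ketone rejoins the route at 5.

Further compounds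
F1 | step 9 | cis-fused 7,8-epoxy-8a-hydroxy-4a-methyl-7-(propan-2-yl)octahydronaphthalen-2(1H)-one, oxirane on the face of 8a-OH and 4a-CH3 | O=C1CC[C@@]2(C)CC[C@]3(C(C)C)O[C@@H]3[C@@]2(O)C1
F2 | step 9 | cis-fused 7,8-epoxy-4a-methyl-2-methylidene-7-(propan-2-yl)octahydronaphthalen-8a(1H)-ol, oxirane on the face of 8a-OH and 4a-CH3 | C=C1CC[C@@]2(C)CC[C@]3(C(C)C)O[C@@H]3[C@@]2(O)C1
F3 | step 5 | (4aS,8aS)-4a-methyl-2-methylidene-7-(propan-2-yl)-1,3,4,4a,5,6-hexahydronaphthalen-8a(2H)-ol | C=C1CC[C@@]2(C)CCC(C(C)C)=C[C@@]2(O)C1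
F4 | step 2 | trimethyl{[(5R)-2-methyl-5-(propan-2-yl)cyclohex-1-en-1-yl]oxy}silane | CC1=C(O[Si](C)(C)C)C[C@H](C(C)C)CC1
F5 | step 2 | (2R,5R)-2-methyl-2-(3-oxobutyl)-5-(propan-2-yl)cyclohexan-1-one | O=C1C[C@H](C(C)C)CC[C@]1(C)CCC(C)=O
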